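**Assumption:** (+)-catechin hydrate (2R,3S) is treated as an allowed commercial chiral-pool starting material. The usual de novo route (geranyl/bromo B-ring aldehyde → 1,3-diarylpropene → Sharpless AD → cyclisation) is deliberately avoided.

## Retrosynthetic overview

1. Target ⇐ 9 by fluoride desilylation, then mild acid removal of the catechol orthoester.
2. C5′–geranyl bond ⇐ Pd allyl–aryl Suzuki coupling of 5′-Bpin arene 7 with geranyl bromide.
3. C5′–B bond ⇐ Ir-catalysed C–H borylation of 5 (key, risk-bearing step): with the catechol tied back as a benzodioxole, H-5′ is the only unhindered aryl C–H.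
4. 5 ⇐ (+)-catechin by chemoselective protection; C2(R) and C3(S) are inherited and never touched.
5. Ring order: A, C and B rings are bought intact; the only ring formed is the temporary dioxole (step 2), opened again in step 6.

## Route

**Step 1**
Reactants: 1 (+)-catechin; 2 tert-butyldimethylsilyl chloride
Product: 3 (2R,3S)-3,5,7-tris(tert-butyldimethylsilyloxy)-2-(3,4-dihydroxyphenyl)chromane (catechol free)
Conditions: PhB(OH)2 (1.05 eq), THF–PhMe azeotrope; then TBSCl (3.6 eq), imidazole (8 eq), DMAP (cat.), DMF, 40 °C; then pinacol, aq. NH4Cl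
Reagents that add atoms: TBSCl, CC(C)(C)[Si](C)(C)Cl (×3)
Why: Transient boronic-ester protection: PhB(OH)2 condenses only with the catechol (five-membered aryl boronate), so imidazole-promoted silylation caps exactly the 3-, 5- and 7-OH groups, and pinacol transesterification then frees the catechol; C2 and C3 are not involved.

**Step 2**
Reactants: 3; 4 triethyl orthoformate
Product: 5 (2R,3S)-3,5,7-tris(TBSO)-2-(2-ethoxy-1,3-benzodioxol-5-yl)chromane (about 1:1 epimers at the orthoester carbon)
Conditions: HC(OEt)3 (3 eq), PPTS (5 mol%), PhMe, 80 °C, 4 Å MS (–EtOH); Et3N-deactivated SiO2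
Reagents that add atoms: triethyl orthoformate, CCOC(OCC)OCC
Why: Acid-catalysed orthoester exchange: the catechol displaces two EtOH to form the five-membered cyclic ethyl orthoformate, a small, base-stable, tied-back dioxole; the new orthoester carbon forms as an epimer mixture that does not matter because it is removed in step 6.

**Step 3**
Reactants: 5; 6 bis(pinacolato)diboron
Product: 7 (2R,3S)-3,5,7-tris(TBSO)-2-[2-ethoxy-7-(4,4,5,5-tetramethyl-1,3,2-dioxaborolan-2-yl)-1,3-benzodioxol-5-yl]chromane (boron at C5′ of the flavan)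
Conditions: [Ir(OMe)(cod)]2 (2.5 mol%), dtbpy (5 mol%), B2pin2 (1.1 eq), THF, 80 °C
Reagents that add atoms: B2pin2, CC1(C)OB(OC1(C)C)B1OC(C)(C)C(C)(C)O1
Why: Sterically controlled Ir C–H borylation, which tolerates a tied-back dioxole oxygen as the only ortho neighbour (benzodioxoles borylate ortho to O), so H-5′ is the single accessible site: H-2′ lies between C1′ and O, H-6′ is ortho to the bulky C2 substituent, H-6 and H-8 are each flanked by two oxygens, and after mono-borylation no unhindered C–H remains; no stereocentre is touched.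

**Step 4**
Reactants: 7; 8 geranyl bromide, (2E)-1-bromo-3,7-dimethylocta-2,6-diene
Product: 9 (2R,3S)-3,5,7-tris(TBSO)-2-[2-ethoxy-7-[(2E)-3,7-dimethylocta-2,6-dien-1-yl]-1,3-benzodioxol-5-yl]chromane
Conditions: geranyl bromide (1.5–2 eq), Pd(dppf)Cl2·CH2Cl2 (5 mol%), K3PO4 (3 eq), THF/H2O (10:1), 50 °C
Reagents that add atoms: geranyl bromide, CC(C)=CCC/C(C)=C/CBr
Why: Suzuki–Miyaura allyl–aryl coupling: Pd(0) ionises geranyl bromide to a π-geranyl complex, the phosphate-activated aryl boronate transmetalates, and reductive elimination at the unsubstituted allyl terminus gives the linear product, with the 2E geometry kept because syn/anti exchange would need a σ-allyl at tertiary C3.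

**Step 5**
Reactants: 9
Product: 10 (2R,3S)-2-[2-ethoxy-7-[(2E)-3,7-dimethylocta-2,6-dien-1-yl]-1,3-benzodioxol-5-yl]chromane-3,5,7-triol
Conditions: TBAF (4 eq), AcOH (4 eq), THF, 0 °C → rt
Reagents that add atoms: none
Why: Buffered fluoride desilylation cleaves the three Si–O bonds while the base-stable orthoester keeps the 4′-oxygen masked, so quinone-methide epimerisation at C2 and catechol autoxidation cannot occur, and the geranyl diene is inert.

**Step 6**
Reactants: 10
Product: 11 target, (2R,3S)-2-[3-[(2E)-3,7-dimethylocta-2,6-dien-1-yl]-4,5-dihydroxyphenyl]chromane-3,5,7-triol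
Conditions: PPTS (0.2 eq), MeOH/H2O (9:1), rt, Ar; Sephadex LH-20
Reagents that add atoms: none
Why: Acid-catalysed orthoester methanolysis/hydrolysis releases the catechol under conditions much milder than those needed to protonate the trisubstituted geranyl olefins (the same window used to remove MOM groups from ortho-geranyl phenols), so no chroman cyclisation occurs and C2/C3 are unaffected.

## Compound list

1 | (+)-catechin, (2R,3S)-2-(3,4-dihydroxyphenyl)chromane-3,5,7-triol | Oc1ccc(cc1O)[C@H]1Oc2cc(O)cc(O)c2C[C@@H]1O | starting material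
2 | tert-butyldimethylsilyl chloride | CC(C)(C)[Si](C)(C)Cl | starting material
3 | (2R,3S)-3,5,7-tris(TBSO)-2-(3,4-dihydroxyphenyl)chromane | Oc1ccc(cc1O)[C@H]1Oc2cc(O[Si](C)(C)C(C)(C)C)cc(O[Si](C)(C)C(C)(C)C)c2C[C@@H]1O[Si](C)(C)C(C)(C)C | intermediate
4 | triethyl orthoformate | CCOC(OCC)OCC | starting material
5 | (2R,3S)-3,5,7-tris(TBSO)-2-(2-ethoxy-1,3-benzodioxol-5-yl)chromane (orthoester epimers) | CCOC1Oc2ccc(cc2O1)[C@H]1Oc2cc(O[Si](C)(C)C(C)(C)C)cc(O[Si](C)(C)C(C)(C)C)c2C[C@@H]1O[Si](C)(C)C(C)(C)C | intermediate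
6 | bis(pinacolato)diboron | CC1(C)OB(OC1(C)C)B1OC(C)(C)C(C)(C)O1 | starting material
7 | (2R,3S)-3,5,7-tris(TBSO)-2-[2-ethoxy-7-(pinacolboryl)-1,3-benzodioxol-5-yl]chromane | CCOC1Oc2c(B3OC(C)(C)C(C)(C)O3)cc(cc2O1)[C@H]1Oc2cc(O[Si](C)(C)C(C)(C)C)cc(O[Si](C)(C)C(C)(C)C)c2C[C@@H]1O[Si](C)(C)C(C)(C)C | intermediate
8 | geranyl bromide, (2E)-1-bromo-3,7-dimethylocta-2,6-diene | CC(C)=CCC/C(C)=C/CBr | starting material
9 | (2R,3S)-3,5,7-tris(TBSO)-2-[2-ethoxy-7-(E)-geranyl-1,3-benzodioxol-5-yl]chromane | CCOC1Oc2c(C/C=C(\C)CCC=C(C)C)cc(cc2O1)[C@H]1Oc2cc(O[Si](C)(C)C(C)(C)C)cc(O[Si](C)(C)C(C)(C)C)c2C[C@@H]1O[Si](C)(C)C(C)(C)C | intermediate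
10 | (2R,3S)-2-[2-ethoxy-7-(E)-geranyl-1,3-benzodioxol-5-yl]chromane-3,5,7-triol | CCOC1Oc2c(C/C=C(\C)CCC=C(C)C)cc(cc2O1)[C@H]1Oc2cc(O)cc(O)c2C[C@@H]1O | intermediate
11 | (2R,3S)-2-[3-[(2E)-3,7-dimethylocta-2,6-dienyl]-4,5-dihydroxyphenyl]chromane-3,5,7-triol | CC(C)=CCC/C(C)=C/Cc1cc([C@H]2Oc3cc(O)cc(O)c3C[C@@H]2O)cc(O)c1O | target

## Totals and main risks

Total steps: 6. Longest linear sequence: 6 (fully linear from 1).

Steps most likely to fail:

- **Step 3 (C–H borylation; site selectivity and activity next to the orthoester oxygen).** Fallback: switch from steric to directing-group control. Borylate catechol 3 directly after in-situ O-borylation with HBpin, so the ArO–Bpin groups direct Ir to the only free ortho position (C5′). Then bis-TBS the catechol, couple as in step 4, and finish with a single fluoride deprotection (no orthoester).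
- **Step 4 (allyl–aryl coupling; linear/E selectivity, protodeboronation, partial aryl-OTBS loss).** Fallback: invert the polarity. Convert 7 to the 5′-bromide (CuBr2 bromodeboronation), then Br/Li exchange, transmetalation to copper (CuBr·SMe2) and SN2 alkylation with geranyl bromide, the classic linear, E-retentive aryl prenylation.
- **Step 1 (one-pot transient boronate / selective tris-silylation).** Fallback: stepwise orthogonal protection. Form the 3′,4′-diphenylmethylene ketal (Ph2CCl2), silylate the three remaining OH groups, then hydrogenolyse the ketal (H2, Pd(OH)2/C; no olefin present yet) to reach 3.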